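Overview, germacrane numbering: C1 ketone, C4–C5 oxirane (C15 methyl on C4), C6 lactone carbinol, C7=C11, C8 propionate, C10 tertiary acetate (C14 methyl), C12 lactone carbonyl, C13 acetoxymethyl.
The strategy rests on the butenolide ring (O, C6, C7, C11, C12). Its tetrasubstituted C7=C11 alkene lies between the oxygen-bearing carbons C6 and C13, so it is a disguised C6–C7≡C11–C13 butynediol unit that takes up C8 (vinyl Grignard) and C12 (CO2) in anti fashion.
The C1 ketone with the C10 methyl carbinol is the hydrate of a C10=C14 methylene ketone. C9–C10–C14 therefore come from 2,3-dibromopropene, whose allyl end adds to a C8 aldehyde and whose vinyl bromide end closes C1–C10 (Ni/Cr).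
The alkynol comes from asymmetric alkynylation of an E-enal (C1–C6 and C15, from 4-pentyn-1-ol) with PMB propargyl ether (C7, C11, C13).
Ring order: butenolide (step 6), oxirane (step 7), ten-membered carbocycle (step 13). The C10 oxygen is added last.
Key step: step 6

Assumption: (S,S)-ProPhenol is taken to deliver the alkynylzinc to the Si face of the enal in step 5, and the sulfonamide ligand enantiomer of step 9 is the one that adds to the Si face of the C8 aldehyde; both senses are checked by Mosher esters on the first batch, and the equally available antipodal ligand is used if the check demands it.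

Step 1
Reactants: 1 4-pentyn-1-ol
Product: 3 (E)-5-iodo-4-methylpent-4-en-1-ol, via alkenylalane 2 (not isolated)
Conditions: AlMe3 (3 equiv), Cp2ZrCl2 (0.25 equiv), CH2Cl2, 0 °C to rt; I2, THF, −30 to 0 °C
Reagents that add atoms: trimethylaluminium C[Al](C)C; iodine [I][I]
Why: Negishi zirconium-catalysed carboalumination adds methyl (C15) and aluminium syn across the terminal alkyne with methyl on the internal carbon C4, and iodinolysis with retention fixes the E geometry that later defines the relative configuration of the oxirane.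

Step 2
Reactants: 3 (E)-5-iodo-4-methylpent-4-en-1-ol
Product: 4 (E)-tert-butyl[(5-iodo-4-methylpent-4-en-1-yl)oxy]dimethylsilane
Conditions: TBSCl, imidazole, CH2Cl2, 0 °C to rt
Reagents that add atoms: tert-butyldimethylsilyl chloride CC(C)(C)[Si](C)(C)Cl
Why: Routine silyl ether formation masks the C1 hydroxyl against the organolithium, organozinc and Grignard steps ahead and can be undone later by fluoride without acid.

Step 3
Reactants: 4 (E)-tert-butyl[(5-iodo-4-methylpent-4-en-1-yl)oxy]dimethylsilane
Product: 6 (E)-6-[(tert-butyldimethylsilyl)oxy]-3-methylhex-2-enal, via alkenyllithium 5 (not isolated)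
Conditions: t-BuLi (2.1 equiv), Et2O, −78 °C; DMF, −78 to 0 °C; aq. NH4Cl
Reagents that add atoms: N,N-dimethylformamide CN(C)C=O
Why: Lithium–iodine exchange on an alkenyl iodide goes with retention, and formylation of the configurationally stable alkenyllithium with DMF brings in C6 as the E-enal.

Step 4
Reactants: 7 propargyl alcohol
Product: 8 1-methoxy-4-[(prop-2-yn-1-yloxy)methyl]benzene (PMB propargyl ether)
Conditions: NaH, PMBCl, Bu4NI (cat.), THF–DMF, 0 °C to rt
Reagents that add atoms: 4-methoxybenzyl chloride COc1ccc(CCl)cc1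
Why: Williamson etherification of the far more acidic hydroxyl leaves the alkyne C–H free and places on the future O13 a group that resists bases, chromium reagents and fluoride and leaves at the end under neutral oxidative conditions.

Step 5
Reactants: 6 (E)-6-[(tert-butyldimethylsilyl)oxy]-3-methylhex-2-enal; 8 PMB propargyl ether
Product: 10 (R,E)-9-[(tert-butyldimethylsilyl)oxy]-1-[(4-methoxybenzyl)oxy]-6-methylnon-5-en-2-yn-4-ol (6R carbinol), via alkynyl(methyl)zinc 9 (not isolated)
Conditions: 8 (3 equiv), ZnMe2 (3 equiv), (S,S)-ProPhenol (10 mol %), Ph3PO (20 mol %), toluene, rt; then 6, 4 °C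
Reagents that add atoms: none
Why: In the Zn–ProPhenol asymmetric alkynylation the dinuclear zinc complex holds the enal and the alkynylzinc 9 side by side and transfers the alkynyl group to the Si face, which sets C6 as R under catalyst control on a substrate class (enals) well suited to this reaction.

Step 6
Reactants: 10 6R dienynol; 11 vinylmagnesium chloride
Product: 14 (R)-5-[(E)-5-(tert-butyldimethylsilyloxy)-2-methylpent-1-en-1-yl]-3-[(4-methoxybenzyloxy)methyl]-4-vinylfuran-2(5H)-one, via oxamagnesacycle 12 (not isolated), via Z-hydroxy acid 13 (not isolated)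
Conditions: 11 (5 equiv, 1.6 M in THF), THF, 65 °C until 10 is consumed; −20 °C, dry CO2 gas, to rt; cold 1 M HCl to pH 3, Et2O
Reagents that add atoms: carbon dioxide O=C=O
Why: The first equivalent of 11 deprotonates the C6 hydroxyl, and the magnesium alkoxide then guides a second vinylmagnesium unit to the near alkyne carbon C7 while magnesium finishes on C11 inside the five-membered oxamagnesacycle 12, a net anti carbomagnesiation that forms C7–C8. The closest known reaction type is exactly this alkoxide-directed addition of vinyl Grignard reagents to propargylic alcohols followed by CO2 capture to give furan-2(5H)-ones, applied here to a secondary carbinol. CO2 carboxylates the sp2 C11–Mg bond with retention and forms C11–C12, so in 13 the carboxyl group lies cis to C6 and the butenolide ring closes on acidification by 5-exo-trig acyl substitution of O6 at C12, whereas C8 is trans and O13 could only form a four-membered ring. No stereocentre is made, the 6R centre rides through as its alkoxide, and the only stereochemical element set, the geometry of the C7=C11 alkene, is dictated by the chelate. The step needs regioselectivity (vinyl to C7, carboxyl to C11) and anti geometry, and both are secured because 10 has a single free hydroxyl and therefore a single possible chelate, helped by the inductive pull of O13 that favours carbanion character at C11. The weak point is expulsion of 4-methoxybenzyl oxide from C13 of 12 to give a vinylallene, which is why a poor alkoxide nucleofuge is kept on O13, heating is limited to what D2O-quenched aliquots show to be necessary, and CO2 is admitted as soon as 10 is consumed.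

Step 7
Reactants: 14 4-vinyl butenolide
Product: 15 (S)-5-{(2R,3R)-3-[3-(tert-butyldimethylsilyloxy)propyl]-3-methyloxiran-2-yl}-3-[(4-methoxybenzyloxy)methyl]-4-vinylfuran-2(5H)-one (4R,5R,6S)
Conditions: D-fructose-derived Shi ketone (3 equiv, in portions), Oxone (2KHSO5·KHSO4·K2SO4), NaHCO3, aq. Na2EDTA, MeCN–CH2(OMe)2, pH about 8, 0 °C
Reagents that add atoms: potassium peroxymonosulfate (KHSO5 of Oxone) [K+].[O-]S(=O)(=O)OO
Why: In the Shi asymmetric epoxidation the chiral dioxirane attacks the only electron-rich alkene, the E-trisubstituted C4=C5 bond, through the spiro transition state on the face that gives the 4R,5R oxirane under reagent control, while the two dienoate alkenes are too electron-poor to react and the low-pH variant with a full charge of ketone spares the acidic C6–H.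

Step 8
Reactants: 15 4R,5R epoxide
Product: 17 (S)-2-{(2R,3R)-3-[3-(tert-butyldimethylsilyloxy)propyl]-3-methyloxiran-2-yl}-4-[(4-methoxybenzyloxy)methyl]-5-oxo-2,5-dihydrofuran-3-carbaldehyde (C8 aldehyde), via vicinal diol 16 (not isolated)
Conditions: OsO4 (3 mol %), NaIO4 (4 equiv), THF–aq. NaH2PO4/Na2HPO4 (pH 7), 0 °C to rt; used at once
Reagents that add atoms: osmium tetroxide O=[Os](=O)(=O)=O (oxygen carrier); sodium periodate [Na+].[O-]I(=O)(=O)=O (terminal oxidant)
Why: In the Lemieux–Johnson cleavage OsO4 dihydroxylates the terminal vinyl group, the least hindered and least electron-poor alkene left, and NaIO4 cleaves diol 16 in the same pot to leave C8 as the aldehyde, the neutral buffer protecting the C6–H that sits next to the oxirane.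

Step 9
Reactants: 17 C8 aldehyde; 18 2,3-dibromopropene
Product: 20 (S)-4-[(S)-3-bromo-1-hydroxybut-3-en-1-yl]-5-{(2R,3R)-3-[3-(tert-butyldimethylsilyloxy)propyl]-3-methyloxiran-2-yl}-3-[(4-methoxybenzyloxy)methyl]furan-2(5H)-one (8S carbinol), via 2-bromoallylchromium 19 (not isolated)
Conditions: CrCl2 (10 mol %), chiral N-[2-(4-isopropyl-4,5-dihydrooxazol-2-yl)aryl]methanesulfonamide ligand (11 mol %), Et3N (11 mol %), Fe(TMHD)3 (2 mol %), Mn powder (2 equiv), Cp2ZrCl2 (1.1 equiv), 2,6-lutidine (1 equiv), MeCN, rt
Reagents that add atoms: none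
Why: In this catalytic asymmetric Nozaki–Hiyama 2-haloallylation, ligand-bound divalent chromium activates only the allylic C–Br bond of 18, and allylchromium 19 adds through a closed six-membered transition state to the Si face of the non-enolisable aldehyde to set C8 as S under ligand control, the vinylic C–Br bond surviving because no nickel is present and Cp2ZrCl2 releasing chromium without exposing the oxirane to a chlorosilane.

Step 10
Reactants: 20 8S 2-bromoallyl carbinol
Product: 21 8-O-propionate of 20
Conditions: (EtCO)2O, pyridine, DMAP (cat.), CH2Cl2, 0 °C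
Reagents that add atoms: propionic anhydride CCC(=O)OC(=O)CC
Why: Nucleophile-catalysed acylation of the only free hydroxyl installs the final C8 ester with retention, since the C8–O bond is not touched, and O8 cannot translactonise because C8 is trans to C12 on the alkene.

Step 11
Reactants: 21 C8 propionate TBS ether
Product: 22 primary C1 alcohol
Conditions: Bu4NF–AcOH (1:1), THF, 0 °C to rt
Reagents that add atoms: none
Why: Fluoride cleavage of the primary silyl ether under acetate buffering avoids both base at C6–H and acid at the oxirane, so that 5-exo attack of the freed C1 hydroxyl on C4 does not start before the alcohol is oxidised.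

Step 12
Reactants: 22 primary C1 alcohol
Product: 23 vinyl bromide aldehyde (C1 aldehyde, C10 bromide)
Conditions: Dess–Martin periodinane, NaHCO3, CH2Cl2, 0 °C
Reagents that add atoms: none
Why: Dess–Martin oxidation under bicarbonate is fast and neutral, stops at the aldehyde and leaves the oxirane, vinyl bromide, esters and PMB ether alone.

Step 13
Reactants: 23 vinyl bromide aldehyde
Product: 25 ten-membered allylic alcohol (4R,5R,6S,8S, both C1 epimers), via alkenylchromium 24 (not isolated)
Conditions: CrCl2 (8 equiv), NiCl2 (0.08 equiv), DMSO, slow addition of 23 to 1 mM final concentration, rt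
Reagents that add atoms: none
Why: In the intramolecular Nozaki–Hiyama–Kishi reaction zerovalent nickel inserts into the C10–Br bond and hands the alkenyl group to chromium, and alkenylchromium 24 tolerates ester, lactone, oxirane and ether groups and adds only to the C1 aldehyde, high dilution favouring ring closure, while the new C1 centre needs no control because it is oxidised next.

Step 14
Reactants: 25 ten-membered allylic alcohol
Product: 26 C10(14)-methylene C1 ketone
Conditions: Dess–Martin periodinane, NaHCO3, CH2Cl2, 0 °C to rt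
Reagents that add atoms: none
Why: Dess–Martin oxidation merges both C1 epimers into one 2-methylene ketone and removes the hydroxyl that could attack C4 of the oxirane across the ring.

Step 15
Reactants: 26 2-methylene ketone
Product: 28 10R tertiary ketol, via C10 hydroperoxide 27 (not isolated)
Conditions: Mn(dpm)3 (15 mol %), PhSiH3 (2.5 equiv), O2 (1 atm), i-PrOH–CH2Cl2, 0 °C; then P(OEt)3, 0 °C to rt
Reagents that add atoms: dioxygen O=O
Why: In this Mukaiyama-type hydration of an enone a manganese hydride made from Mn(dpm)3 and PhSiH3 transfers a hydrogen atom to the terminal C14, the tertiary C10 radical next to the ketone captures O2, and P(OEt)3 reduces hydroperoxide 27, with C10 set by substrate control through approach of O2 to the outer face of the ring, an outcome (10R) that is expected but not assured.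

Step 16
Reactants: 28 tertiary ketol PMB ether
Product: 29 C10,C13 diol
Conditions: DDQ, CH2Cl2–aq. NaH2PO4/Na2HPO4 (pH 7), 0 °C
Reagents that add atoms: none
Why: Oxidative PMB cleavage by DDQ proceeds by hydride abstraction from the electron-rich benzylic position only, under neutral conditions that leave the oxirane, ketol, lactone and propionate intact.

Step 17
Reactants: 29 C10,C13 diol
Product: 30 target CNP0285168.1
Conditions: Ac2O (10 equiv), DMAP (2 equiv), CH2Cl2, rt
Reagents that add atoms: acetic anhydride CC(=O)OC(C)=O
Why: In the DMAP-promoted acylation the primary C13 hydroxyl is acetylated at once, which forestalls propionyl migration from O8 to O13, and the excess reagent then acylates the hindered tertiary C10 hydroxyl without breaking any bond to a stereocentre.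

Compound list
1 | 4-pentyn-1-ol | C#CCCCO | starting material
2 | (E)-[5-(dimethylaluminooxy)-2-methylpent-1-en-1-yl]dimethylalane | C[Al](C)OCCC/C(C)=C/[Al](C)C | intermediate
3 | (E)-5-iodo-4-methylpent-4-en-1-ol | OCCC/C(C)=C/I | intermediate
4 | (E)-tert-butyl[(5-iodo-4-methylpent-4-en-1-yl)oxy]dimethylsilane | I/C=C(\C)CCCO[Si](C)(C)C(C)(C)C | intermediate
5 | (E)-[5-(tert-butyldimethylsilyloxy)-2-methylpent-1-en-1-yl]lithium | [Li]/C=C(\C)CCCO[Si](C)(C)C(C)(C)C | intermediate
6 | (E)-6-[(tert-butyldimethylsilyl)oxy]-3-methylhex-2-enal | O=C/C=C(\C)CCCO[Si](C)(C)C(C)(C)C | intermediate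
7 | propargyl alcohol | C#CCO | starting material
8 | 1-methoxy-4-[(prop-2-yn-1-yloxy)methyl]benzene | C#CCOCc1ccc(OC)cc1 | intermediate
9 | methyl{3-[(4-methoxybenzyl)oxy]prop-1-yn-1-yl}zinc | C[Zn]C#CCOCc1ccc(OC)cc1 | intermediate
10 | (R,E)-9-[(tert-butyldimethylsilyl)oxy]-1-[(4-methoxybenzyl)oxy]-6-methylnon-5-en-2-yn-4-ol | O[C@@H](C#CCOCc1ccc(OC)cc1)/C=C(\C)CCCO[Si](C)(C)C(C)(C)C | intermediate
11 | vinylmagnesium chloride | C=C[Mg]Cl | starting material
12 | five-membered oxamagnesacycle (ring O6, C6, C7, C11, Mg; vinyl on C7, PMBOCH2 on C11) | C=CC1=C(COCc2ccc(OC)cc2)[Mg]O[C@@H]1/C=C(\C)CCCO[Si](C)(C)C(C)(C)C | intermediate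
13 | (Z)-hydroxy acid, C12 carboxyl cis to the 6R carbinol | OC(=O)/C(COCc1ccc(OC)cc1)=C(/C=C)[C@H](O)/C=C(\C)CCCO[Si](C)(C)C(C)(C)C | intermediate
14 | (R)-5-[(E)-5-(tert-butyldimethylsilyloxy)-2-methylpent-1-en-1-yl]-3-[(4-methoxybenzyloxy)methyl]-4-vinylfuran-2(5H)-one | C=CC1=C(COCc2ccc(OC)cc2)C(=O)O[C@@H]1/C=C(\C)CCCO[Si](C)(C)C(C)(C)C | intermediate
15 | 4R,5R,6S epoxy vinyl butenolide | C=CC1=C(COCc2ccc(OC)cc2)C(=O)O[C@@H]1[C@H]1O[C@]1(C)CCCO[Si](C)(C)C(C)(C)C | intermediate
16 | 1,2-diol from the vinyl group of 15 (carbinol epimers) | OCC(O)C1=C(COCc2ccc(OC)cc2)C(=O)O[C@@H]1[C@H]1O[C@]1(C)CCCO[Si](C)(C)C(C)(C)C | intermediate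
17 | C8 aldehyde (4-formyl butenolide, 4R,5R,6S) | O=CC1=C(COCc2ccc(OC)cc2)C(=O)O[C@@H]1[C@H]1O[C@]1(C)CCCO[Si](C)(C)C(C)(C)C | intermediate
18 | 2,3-dibromopropene | BrCC(Br)=C | starting material
19 | (2-bromoallyl)chromium dichloride, ligand-bound | C=C(Br)C[Cr](Cl)Cl | intermediate
20 | 8S 2-bromoallyl carbinol (4R,5R,6S,8S) | O[C@@H](CC(Br)=C)C1=C(COCc2ccc(OC)cc2)C(=O)O[C@@H]1[C@H]1O[C@]1(C)CCCO[Si](C)(C)C(C)(C)C | intermediate
21 | C8 propionate of 20 | CCC(=O)O[C@@H](CC(Br)=C)C1=C(COCc2ccc(OC)cc2)C(=O)O[C@@H]1[C@H]1O[C@]1(C)CCCO[Si](C)(C)C(C)(C)C | intermediate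
22 | C1 primary alcohol | CCC(=O)O[C@@H](CC(Br)=C)C1=C(COCc2ccc(OC)cc2)C(=O)O[C@@H]1[C@H]1O[C@]1(C)CCCO | intermediate
23 | C1 aldehyde with C10 vinyl bromide | CCC(=O)O[C@@H](CC(Br)=C)C1=C(COCc2ccc(OC)cc2)C(=O)O[C@@H]1[C@H]1O[C@]1(C)CCC=O | intermediate
24 | C10 alkenylchromium dichloride of 23 | CCC(=O)O[C@@H](CC(=C)[Cr](Cl)Cl)C1=C(COCc2ccc(OC)cc2)C(=O)O[C@@H]1[C@H]1O[C@]1(C)CCC=O | intermediate
25 | ten-membered allylic alcohol, C10(14)-methylene, C1 epimers | CCC(=O)O[C@H]1CC(=C)C(O)CC[C@@]2(C)O[C@@H]2[C@H]2OC(=O)C(COCc3ccc(OC)cc3)=C12 | intermediate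
26 | ten-membered 2-methylene ketone | CCC(=O)O[C@H]1CC(=C)C(=O)CC[C@@]2(C)O[C@@H]2[C@H]2OC(=O)C(COCc3ccc(OC)cc3)=C12 | intermediate
27 | 10R tertiary hydroperoxide | CCC(=O)O[C@H]1C[C@@](C)(OO)C(=O)CC[C@@]2(C)O[C@@H]2[C@H]2OC(=O)C(COCc3ccc(OC)cc3)=C12 | intermediate
28 | 10R tertiary ketol, O13 PMB ether | CCC(=O)O[C@H]1C[C@@](C)(O)C(=O)CC[C@@]2(C)O[C@@H]2[C@H]2OC(=O)C(COCc3ccc(OC)cc3)=C12 | intermediate
29 | C10,C13 diol | CCC(=O)O[C@H]1C[C@@](C)(O)C(=O)CC[C@@]2(C)O[C@@H]2[C@H]2OC(=O)C(CO)=C12 | intermediate
30 | CNP0285168.1 (4R,5R,6S,8S,10R) | CCC(=O)O[C@H]1C[C@@](C)(OC(C)=O)C(=O)CC[C@@]2(C)O[C@@H]2[C@H]2OC(=O)C(COC(C)=O)=C12 | target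

Total step count: 17. Longest linear sequence: 16 steps (from 1 through steps 1–3 and 5–17); step 4 is the only side branch.

Risk 1 (step 6): carbomagnesiation of the hindered secondary alkoxide may be slow. On long heating the alkenylmagnesium may then lose the C13 alkoxide by β-elimination, so that material drains away before CO2 is admitted. The fallback replaces anti-carbomagnesiation of the alkynol by syn-carbocupration of an ynoate, in which C12 is in place from the start and C13 is attached last. It sets out from enal 6. Zn–ProPhenol addition of methyl propiolate under the conditions of step 5 should give methyl (R,E)-9-[(tert-butyldimethylsilyl)oxy]-4-hydroxy-6-methylnon-5-en-2-ynoate F1. A vinyl cuprate (vinylmagnesium bromide, CuI, THF, −78 °C, one extra equivalent for the hydroxyl) adds syn, with vinyl to C7 and copper to C11, which leaves the ester cis to C6. An iodine quench at −78 °C followed by mild acid should give the 3-iodo-4-vinylbutenolide F2. Stille coupling with (tributylstannyl)methanol (Pd(PPh3)4, dioxane, 80 °C) should give the 3-(hydroxymethyl)-4-vinylbutenolide F3. 4-Methoxybenzyl trichloroacetimidate with catalytic La(OTf)3 then brings the sequence back to the route at 14.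

Risk 2 (step 13): oxidative addition to the 2-bromoalkene may be sluggish, oligomerisation may outrun closure of the strained ten-membered ring, and the chromium alkoxide formed at C1 may open the oxirane at C4 across the ring. The fallback closes the same C1–C10 bond by acyl cross-coupling in place of carbonyl addition. It sets out from aldehyde 23. Pinnick oxidation (NaClO2, NaH2PO4, 2-methyl-2-butene, t-BuOH–H2O) should give the C1 carboxylic acid F4. This acid is kept cold and coupled at once (4-methylbenzenethiol, EDC, DMAP cat., CH2Cl2, 0 °C), so that it does not lactonise onto C4, to give the S-(4-methylphenyl) thioester F5. Exchange with Me3SnSnMe3 under Pd(PPh3)4 catalysis (dioxane, 80 °C) should convert the vinyl bromide into the alkenylstannane thioester F6. A neutral Liebeskind-type thioester–stannane ketone coupling (Pd2(dba)3, P(2-furyl)3, CuOP(O)Ph2, THF, high dilution) should then close the ring and return directly at enone 26. Step 14 is skipped and no C1 alkoxide ever faces the oxirane.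

Risk 3 (step 15): oxygen capture at the planar C10 radical may show poor facial selectivity or prefer the wrong face, since only the ring conformation controls it. The fallback replaces radical capture of O2 by reagent-controlled oxygen-atom transfer to a defined enol ether (asymmetric Rubottom oxidation). It sets out from enone 26. 1,4-Hydrosilylation (Et3SiH, RhCl(PPh3)3 cat., THF, 50 °C) should give the C1(10) triethylsilyl enol ether F7. Epoxidation with the dioxirane of whichever Shi ketone enantiomer (D-fructose- or L-sorbose-derived) matches the 10R face, under the conditions of step 7, should give the silyloxy oxirane F8. This collapses hydrolytically on work-up and returns to the route at ketol 28.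

Further compounds
F1 | step 6 | methyl (R,E)-9-[(tert-butyldimethylsilyl)oxy]-4-hydroxy-6-methylnon-5-en-2-ynoate | COC(=O)C#C[C@H](O)/C=C(\C)CCCO[Si](C)(C)C(C)(C)C
F2 | step 6 | 3-iodo-4-vinylbutenolide | C=CC1=C(I)C(=O)O[C@@H]1/C=C(\C)CCCO[Si](C)(C)C(C)(C)C
F3 | step 6 | 3-(hydroxymethyl)-4-vinylbutenolide | C=CC1=C(CO)C(=O)O[C@@H]1/C=C(\C)CCCO[Si](C)(C)C(C)(C)C
F4 | step 13 | C1 carboxylic acid | CCC(=O)O[C@@H](CC(Br)=C)C1=C(COCc2ccc(OC)cc2)C(=O)O[C@@H]1[C@H]1O[C@]1(C)CCC(=O)O
F5 | step 13 | S-(4-methylphenyl) thioester | CCC(=O)O[C@@H](CC(Br)=C)C1=C(COCc2ccc(OC)cc2)C(=O)O[C@@H]1[C@H]1O[C@]1(C)CCC(=O)Sc1ccc(C)cc1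
F6 | step 13 | alkenylstannane thioester | CCC(=O)O[C@@H](CC(=C)[Sn](C)(C)C)C1=C(COCc2ccc(OC)cc2)C(=O)O[C@@H]1[C@H]1O[C@]1(C)CCC(=O)Sc1ccc(C)cc1
F7 | step 15 | C1(10) triethylsilyl enol ether | CCC(=O)O[C@H]1CC(C)=C(O[Si](CC)(CC)CC)CC[C@@]2(C)O[C@@H]2[C@H]2OC(=O)C(COCc3ccc(OC)cc3)=C12
F8 | step 15 | silyloxy oxirane | CCC(=O)O[C@H]1C[C@@]3(C)OC3(O[Si](CC)(CC)CC)CC[C@@]2(C)O[C@@H]2[C@H]2OC(=O)C(COCc4ccc(OC)cc4)=C12
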